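**Plan** (labdane numbering throughout, also for open-chain compounds: ring A = C1–C5, C10; ring B = C5–C10)

1. Endgame cuts: the C6 and C7 esters go back to a 7α-hydroxy-6-ketone, and the C6 ketone to a C6 nitro group (Nef reaction).
2. Enabling feature: ring B is a cyclohexene whose C8=C9 bond lies opposite C5–C6, so C5–C10 and C6–C7 are the two σ-bonds of a [4+2] retron; C5 and C10 are also bridged by C1–C4 of ring A, so one intramolecular cycloaddition closes both rings from an open-chain nitrotriene with a single stereocentre (C2).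
3. Triene cuts: C5=C6 (Henry), C7 and C17 onto C8 (double methyl addition, dehydration), C10–CH3 (enol triflate, Negishi), C9–C11 (β-ketoester alkylation), C1–C2 (vinylogous aldol).
4. Forward order: side-chain iodide; acetal aldehyde; aldol, alkylation, stereodefined tetrasubstituted C9=C10, diene, nitroalkene; rings A and B together; C6/C7 oxygenation; esters; desilylation.
5. Stereochemistry: C2 from the catalytic asymmetric aldol; C5 and C10 from the cycloaddition under C2 control; C7 by α-face enolate hydroxylation; C6 by α-face hydride delivery; C13=C14 (E) from syn-carboalumination; C9=C10 from the chelated Z-enol triflate.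

Key step: step 16

Remark (assumption): Ti(OiPr)4/(R)-BINOL is taken to give the (S)-carbinol in step 7; the sense would be checked on 13 as its Mosher esters and (S)-BINOL used if it proved opposite.
Abbreviations: TBS = tert-butyldimethylsilyl; TBDPS = tert-butyldiphenylsilyl.

**Route**

Step 1
Reactants: 1 4-(tert-butyldimethylsilyloxy)but-1-yne
Product: 3 (E)-5-(TBSO)-3-methylpent-2-en-1-ol, via alkenylalane 2 (not isolated)
Conditions: Me3Al, Cp2ZrCl2 (cat.), CH2Cl2, 0 °C → rt; then n-BuLi, (CH2O)n, THF, −78 °C → rt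
Reagents that add atoms: trimethylaluminium (C[Al](C)C); formaldehyde as paraformaldehyde (C=O)
Why: Zirconium-catalysed carboalumination (Negishi) should add CH3–Al syn with the methyl on the internal carbon, and the derived alkenylalanate should attack formaldehyde with retention, which fixes the E geometry of C13=C14.

Step 2
Reactants: 3 (E)-5-(TBSO)-3-methylpent-2-en-1-ol
Product: 4 (E)-5-(TBSO)-1-(TBDPSO)-3-methylpent-2-ene
Conditions: TBDPSCl, imidazole, DMF, rt
Reagents that add atoms: tert-butyldiphenylsilyl chloride (CC(C)(C)[Si](Cl)(c1ccccc1)c1ccccc1)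
Why: Standard silylation of a primary allylic alcohol with a chlorosilane and imidazole.

Step 3
Reactants: 4 (E)-5-(TBSO)-1-(TBDPSO)-3-methylpent-2-ene
Product: 5 (E)-5-(TBDPSO)-3-methylpent-3-en-1-ol
Conditions: PPTS, EtOH, 50 °C
Reagents that add atoms: none
Why: Acid-catalysed solvolysis (selective desilylation) should cleave the primary TBS ether far faster than the bulkier TBDPS ether.

Step 4
Reactants: 5 (E)-5-(TBDPSO)-3-methylpent-3-en-1-ol
Product: 6 (E)-1-(TBDPSO)-5-iodo-3-methylpent-2-ene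
Conditions: I2, PPh3, imidazole, CH2Cl2, 0 °C → rt
Reagents that add atoms: iodine (II)
Why: Appel-type iodination of a primary alcohol through the alkoxyphosphonium salt and SN2 displacement by iodide.

Step 5
Reactants: 7 2,2-dimethylpent-4-enal
Product: 8 5,5-dimethoxy-4,4-dimethylpent-1-ene
Conditions: HC(OMe)3, MeOH, TsOH (cat.), rt
Reagents that add atoms: trimethyl orthoformate (COC(OC)OC)
Why: Acid-catalysed acetalisation, driven by the orthoformate as water scavenger, masks the neopentyl aldehyde (C5) for the basic and organometallic steps.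

Step 6
Reactants: 8 5,5-dimethoxy-4,4-dimethylpent-1-ene
Product: 10 4,4-dimethoxy-3,3-dimethylbutanal, via ozonide 9 (not isolated)
Conditions: O3, CH2Cl2, −78 °C; then PPh3, −78 °C → rt
Reagents that add atoms: ozone ([O-][O+]=O)
Why: Ozonolysis of the only alkene with reductive work-up should give the aldehyde (C2), the acetal being inert.

Step 7
Reactants: 10 4,4-dimethoxy-3,3-dimethylbutanal; 11 1-methoxy-1,3-bis(trimethylsilyloxy)buta-1,3-diene
Product: 13 methyl (S)-5-hydroxy-8,8-dimethoxy-7,7-dimethyl-3-oxooctanoate, via bis-silyl aldol adduct 12 (not isolated)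
Conditions: Ti(OiPr)4 (10 mol %), (R)-BINOL (10 mol %), 4 Å MS, THF, −78 °C → rt; then PPTS, MeOH, 0 °C
Reagents that add atoms: none
Why: Catalytic asymmetric vinylogous Mukaiyama aldol addition, in which the titanium BINOLate should bind the aldehyde and expose one face to the γ-carbon of the silyl dienolate, setting the C2 carbinol stereocentre (the only stereocentre carried into the key step) while mild methanolysis frees the β-ketoester.

Step 8
Reactants: 13 methyl (S)-5-hydroxy-8,8-dimethoxy-7,7-dimethyl-3-oxooctanoate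
Product: 14 methyl (S)-5-(TBSO)-8,8-dimethoxy-7,7-dimethyl-3-oxooctanoate
Conditions: TBSCl, imidazole, DMF, rt
Reagents that add atoms: tert-butyldimethylsilyl chloride (CC(C)(C)[Si](C)(C)Cl)
Why: Silylation of the secondary alcohol; a silyl ether is chosen because a β-acyloxy ketone would eliminate under the basic conditions of steps 9 and 10.

Step 9
Reactants: 14 methyl (S)-5-(TBSO)-8,8-dimethoxy-7,7-dimethyl-3-oxooctanoate; 6 (E)-1-(TBDPSO)-5-iodo-3-methylpent-2-ene
Product: 15 methyl (5S)-5-(TBSO)-2-[(E)-5-(TBDPSO)-3-methylpent-3-enyl]-8,8-dimethoxy-7,7-dimethyl-3-oxooctanoate (both epimers at the α-carbon)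
Conditions: K2CO3, acetone, reflux
Reagents that add atoms: none
Why: C-alkylation of the β-ketoester potassium enolate with the primary iodide (SN2) joins C9 to C11; the new C9 centre is inconsequential because it becomes sp2 in step 10.

Step 10
Reactants: 15 alkylated β-ketoester
Product: 17 methyl (2Z)-5-(TBSO)-2-[(E)-5-(TBDPSO)-3-methylpent-3-enyl]-8,8-dimethoxy-7,7-dimethyl-3-(trifluoromethylsulfonyloxy)oct-2-enoate, via sodium enolate 16 (not isolated)
Conditions: NaH, THF, 0 °C; then PhNTf2, 0 °C → rt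
Reagents that add atoms: N-phenylbis(trifluoromethanesulfonimide) (O=S(=O)(N(c1ccccc1)S(=O)(=O)C(F)(F)F)C(F)(F)F)
Why: O-sulfonylation of the chelated sodium enolate, in which sodium bridges the enolate and ester oxygens, should give the enol triflate with OTf cis to the ester (Z), the geometry that later places the C10 methyl inside and the tether outside on the diene.

Step 11
Reactants: 17 (Z)-enol triflate
Product: 18 methyl (2E)-5-(TBSO)-2-[(E)-5-(TBDPSO)-3-methylpent-3-enyl]-8,8-dimethoxy-3,7,7-trimethyloct-2-enoate (silyloxy carbon as in 14)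
Conditions: Me2Zn, Pd(PPh3)4 (5 mol %), THF, 0 °C → rt
Reagents that add atoms: dimethylzinc (C[Zn]C)
Why: Negishi cross-coupling of the enol triflate under zerovalent palladium catalysis should proceed with retention of alkene geometry and tolerate the ester, giving the stereodefined tetrasubstituted C9=C10 alkene.

Step 12
Reactants: 18 tetrasubstituted enoate
Product: 19 (3E)-6-(TBSO)-3-[(E)-5-(TBDPSO)-3-methylpent-3-enyl]-9,9-dimethoxy-2,4,8,8-tetramethylnon-3-en-2-ol (silyloxy carbon as in 14)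
Conditions: MeLi, CeCl3 (anhydrous), THF, −78 → 0 °C
Reagents that add atoms: methyllithium ([Li]C)
Why: Double 1,2-addition of the weakly basic methylcerium reagent to the hindered ester should give the tertiary allylic alcohol, which supplies C7 and the C8 methyl, without γ-deprotonation.

Step 13
Reactants: 19 tertiary allylic alcohol
Product: 20 (3E)-6-(TBSO)-3-[(E)-5-(TBDPSO)-3-methylpent-3-enyl]-9,9-dimethoxy-2,4,8,8-tetramethylnona-1,3-diene (silyloxy carbon as in 14)
Conditions: Burgess reagent (methyl N-(triethylammoniumsulfonyl)carbamate), toluene, 50 °C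
Reagents that add atoms: none
Why: Dehydration with the Burgess reagent by syn-elimination of the sulfamate ester; only the two methyl groups carry β-hydrogens, so the diene C7=C8–C9=C10 should form without touching the C9=C10 geometry.

Step 14
Reactants: 20 diene acetal
Product: 21 (6E)-4-(TBSO)-7-[(E)-5-(TBDPSO)-3-methylpent-3-enyl]-2,2,6,8-tetramethylnona-6,8-dienal (silyloxy carbon as in 14)
Conditions: PPTS (0.3 equiv), acetone/H2O 10:1, 45 °C
Reagents that add atoms: water (O)
Why: Mild acid-catalysed acetal hydrolysis should unmask the C5 aldehyde while the silyl ethers and the diene persist.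

Step 15
Reactants: 21 diene aldehyde
Product: 23 (1E,7E)-5-(TBSO)-8-[(E)-5-(TBDPSO)-3-methylpent-3-enyl]-3,3,7,9-tetramethyl-1-nitrodeca-1,7,9-triene (silyloxy carbon as in 14), via nitroaldol 22 (not isolated)
Conditions: MeNO2, KOtBu (cat.), THF/t-BuOH, 0 °C; concentrate; then MsCl, Et3N, CH2Cl2, −20 → 0 °C
Reagents that add atoms: nitromethane (C[N+](=O)[O-])
Why: Henry (nitroaldol) addition to the neopentyl aldehyde followed by mesylation and E1cB elimination should give the thermodynamically favoured (E)-nitroalkene, the dienophile C5=C6.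

Step 16
Reactants: 23 nitrotriene
Product: 24 2α-(TBSO)-15-(TBDPSO)-6α-nitrolabda-8,13E-diene (5α-H; 10β-CH3)
Conditions: toluene (0.01 M), BHT (cat.), 100 °C, sealed tube
Reagents that add atoms: none
Why: Thermal intramolecular Diels–Alder reaction: a concerted but asynchronous [4+2] cycloaddition of the electron-poor (E)-nitroalkene C5=C6 (LUMO) to the tetrasubstituted diene C7=C8–C9=C10 (HOMO), in which the C5–C10 bond between the nitroalkene β-carbon and the fully substituted diene terminus is the more advanced. The closest known reaction types are the thermal cyclisations of (E)-1-nitro-1,7,9-decatrienes to trans-fused nitro-octalins and of 7-methyl-1,7,9-decatrienes to angularly methylated octalins. Ring A closes through C5–C10 as a six-membered carbocycle over the four-carbon tether C1–C4 held in a chair, and ring B closes as the cyclohexene through C6–C7 with the new C8=C9 double bond. C5 and C10 should become trans (5α-H, 10β-CH3) because the E-configured C9=C10 terminus carries the tether outside and the methyl inside while the nitro group of the E dienophile lies endo; C6 (6α-nitro) is set by the same endo mode and is erased in step 17. The absolute sense follows from C2, since only the chair with the silyloxy group equatorial is accessible: addition to the other diene face would place that group syn-axial to both the C4 and the C10 methyl groups. The step needs trans over cis ring fusion and a cycloaddition faster than a [1,5]-hydrogen shift of the Z-methyl diene; the endo preference of the nitro group, the activated dienophile and high dilution with a radical inhibitor serve this, and the regiochemistry is enforced by the tether.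

Step 17
Reactants: 24 6α-nitro octalin
Product: 26 2α-(TBSO)-15-(TBDPSO)labda-8,13E-dien-6-one, via sodium nitronate 25 (not isolated)
Conditions: NaOMe, MeOH/THF, 0 °C; then aq. TiCl3, NH4OAc (pH 5–6), rt
Reagents that add atoms: water (O)
Why: Nef reaction in its reductive variant: the nitronate is reduced by trivalent titanium to the imine, which hydrolyses at buffered pH to the C6 ketone under conditions that should leave alkenes and silyl ethers intact.

Step 18
Reactants: 26 C6 ketone
Product: 28 7α-hydroxy-2α-(TBSO)-15-(TBDPSO)labda-8,13E-dien-6-one, via potassium dienolate 27 (not isolated)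
Conditions: KN(SiMe3)2, THF, −78 °C; then 2-(phenylsulfonyl)-3-phenyloxaziridine, −78 °C; AcOH quench at −78 °C
Reagents that add atoms: 2-(phenylsulfonyl)-3-phenyloxaziridine (O=S(=O)(N1OC1c1ccccc1)c1ccccc1)
Why: Electrophilic hydroxylation of the kinetic dienolate (deprotonation at the allylic C7 methylene, not at the hindered C5) by the N-sulfonyloxaziridine should occur at C7 from the α face, opposite the axial C10 and C4β methyl groups, setting the 7α-hydroxyl.

Step 19
Reactants: 28 7α-hydroxy ketone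
Product: 29 2α,7α-dihydroxy-15-(TBDPSO)labda-8,13E-dien-6-one
Conditions: CSA (0.2 equiv), MeOH/CH2Cl2 1:1, 0 °C → rt
Reagents that add atoms: none
Why: Acid-catalysed methanolysis should remove the secondary TBS ether selectively in the presence of the more robust primary TBDPS ether.

Step 20
Reactants: 29 2α,7α-diol
Product: 30 2α,7α-diacetoxy-15-(TBDPSO)labda-8,13E-dien-6-one
Conditions: Ac2O, pyridine, DMAP (cat.), CH2Cl2, 0 °C → rt
Reagents that add atoms: acetic anhydride (CC(=O)OC(C)=O)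
Why: DMAP-catalysed acetylation of both secondary hydroxyls installs the two acetates of the target in one operation.

Step 21
Reactants: 30 diacetoxy ketone
Product: 31 2α,7α-diacetoxy-15-(TBDPSO)labda-8,13E-dien-6β-ol
Conditions: NaBH4, CeCl3·7H2O, MeOH, −40 °C
Reagents that add atoms: none
Why: Hydride reduction under Luche conditions should occur from the α face, because the β face of C6 is blocked by the syn-axial C4β and C10 methyl groups, giving the axial 6β-alcohol, and the 7α-acetate cannot migrate to a trans-diaxial neighbour.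

Step 22
Reactants: 31 6β-alcohol
Product: 32 2α,7α-diacetoxy-6β-(3-methylbutanoyloxy)-15-(TBDPSO)labda-8,13E-diene
Conditions: 3-methylbutanoyl chloride, DMAP, pyridine, CH2Cl2, 40 °C
Reagents that add atoms: 3-methylbutanoyl chloride (CC(C)CC(=O)Cl)
Why: Nucleophilic-catalysed acylation (DMAP, acyl chloride) of the hindered axial 6β-hydroxyl.

Step 23
Reactants: 32 silyl-protected triester
Product: 33 2α,7α-diacetoxy-6β-(3-methylbutanoyloxy)labda-8,13E-dien-15-ol (CNP0257091.1)
Conditions: HF·pyridine, THF/pyridine, 0 °C → rt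
Reagents that add atoms: none
Why: Fluoride-mediated cleavage of the primary silyl ether under buffered, non-basic conditions that should leave the three esters untouched.

**Compound list**

1 | 4-(tert-butyldimethylsilyloxy)but-1-yne | C#CCCO[Si](C)(C)C(C)(C)C | starting material
2 | [(E)-4-(TBSO)-2-methylbut-1-enyl]dimethylaluminium (not isolated) | C[Al](C)/C=C(\C)CCO[Si](C)(C)C(C)(C)C | intermediate
3 | (E)-5-(TBSO)-3-methylpent-2-en-1-ol | OC/C=C(\C)CCO[Si](C)(C)C(C)(C)C | intermediate
4 | (E)-5-(TBSO)-1-(TBDPSO)-3-methylpent-2-ene | CC(C)(C)[Si](C)(C)OCC/C(C)=C/CO[Si](c1ccccc1)(c1ccccc1)C(C)(C)C | intermediate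
5 | (E)-5-(TBDPSO)-3-methylpent-3-en-1-ol | OCC/C(C)=C/CO[Si](c1ccccc1)(c1ccccc1)C(C)(C)C | intermediate
6 | (E)-1-(TBDPSO)-5-iodo-3-methylpent-2-ene | ICC/C(C)=C/CO[Si](c1ccccc1)(c1ccccc1)C(C)(C)C | intermediate
7 | 2,2-dimethylpent-4-enal | C=CCC(C)(C)C=O | starting material
8 | 5,5-dimethoxy-4,4-dimethylpent-1-ene | C=CCC(C)(C)C(OC)OC | intermediate
9 | 3-(3,3-dimethoxy-2,2-dimethylpropyl)-1,2,4-trioxolane (not isolated) | COC(OC)C(C)(C)CC1OCOO1 | intermediate
10 | 4,4-dimethoxy-3,3-dimethylbutanal | O=CCC(C)(C)C(OC)OC | intermediate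
11 | 1-methoxy-1,3-bis(trimethylsilyloxy)buta-1,3-diene | COC(O[Si](C)(C)C)=CC(=C)O[Si](C)(C)C | starting material
12 | methyl (S)-8,8-dimethoxy-7,7-dimethyl-3,5-bis(trimethylsilyloxy)oct-2-enoate (not isolated) | COC(=O)C=C(O[Si](C)(C)C)C[C@@H](O[Si](C)(C)C)CC(C)(C)C(OC)OC | intermediate
13 | methyl (S)-5-hydroxy-8,8-dimethoxy-7,7-dimethyl-3-oxooctanoate | COC(=O)CC(=O)C[C@@H](O)CC(C)(C)C(OC)OC | intermediate
14 | methyl (S)-5-(TBSO)-8,8-dimethoxy-7,7-dimethyl-3-oxooctanoate | COC(=O)CC(=O)C[C@@H](O[Si](C)(C)C(C)(C)C)CC(C)(C)C(OC)OC | intermediate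
15 | methyl (5S)-5-(TBSO)-2-[(E)-5-(TBDPSO)-3-methylpent-3-enyl]-8,8-dimethoxy-7,7-dimethyl-3-oxooctanoate, both α-epimers | COC(=O)C(CC/C(C)=C/CO[Si](c1ccccc1)(c1ccccc1)C(C)(C)C)C(=O)C[C@@H](O[Si](C)(C)C(C)(C)C)CC(C)(C)C(OC)OC | intermediate
16 | sodium (Z)-enolate of 15 (not isolated) | [Na+].COC(=O)/C(CC/C(C)=C/CO[Si](c1ccccc1)(c1ccccc1)C(C)(C)C)=C(\[O-])C[C@@H](O[Si](C)(C)C(C)(C)C)CC(C)(C)C(OC)OC | intermediate
17 | (2Z)-enol triflate of 15 (OTf cis to CO2Me) | COC(=O)/C(CC/C(C)=C/CO[Si](c1ccccc1)(c1ccccc1)C(C)(C)C)=C(\OS(=O)(=O)C(F)(F)F)C[C@@H](O[Si](C)(C)C(C)(C)C)CC(C)(C)C(OC)OC | intermediate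
18 | methyl (2E)-5-(TBSO)-2-[(E)-5-(TBDPSO)-3-methylpent-3-enyl]-8,8-dimethoxy-3,7,7-trimethyloct-2-enoate (CH3 cis to CO2Me) | COC(=O)/C(CC/C(C)=C/CO[Si](c1ccccc1)(c1ccccc1)C(C)(C)C)=C(\C)C[C@@H](O[Si](C)(C)C(C)(C)C)CC(C)(C)C(OC)OC | intermediate
19 | (3E)-6-(TBSO)-3-[(E)-5-(TBDPSO)-3-methylpent-3-enyl]-9,9-dimethoxy-2,4,8,8-tetramethylnon-3-en-2-ol | CC(C)(O)/C(CC/C(C)=C/CO[Si](c1ccccc1)(c1ccccc1)C(C)(C)C)=C(\C)C[C@@H](O[Si](C)(C)C(C)(C)C)CC(C)(C)C(OC)OC | intermediate
20 | (3E)-6-(TBSO)-3-[(E)-5-(TBDPSO)-3-methylpent-3-enyl]-9,9-dimethoxy-2,4,8,8-tetramethylnona-1,3-diene | C=C(C)/C(CC/C(C)=C/CO[Si](c1ccccc1)(c1ccccc1)C(C)(C)C)=C(\C)C[C@@H](O[Si](C)(C)C(C)(C)C)CC(C)(C)C(OC)OC | intermediate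
21 | (6E)-4-(TBSO)-7-[(E)-5-(TBDPSO)-3-methylpent-3-enyl]-2,2,6,8-tetramethylnona-6,8-dienal | C=C(C)/C(CC/C(C)=C/CO[Si](c1ccccc1)(c1ccccc1)C(C)(C)C)=C(\C)C[C@@H](O[Si](C)(C)C(C)(C)C)CC(C)(C)C=O | intermediate
22 | (7E)-5-(TBSO)-8-[(E)-5-(TBDPSO)-3-methylpent-3-enyl]-3,3,7,9-tetramethyl-1-nitrodeca-7,9-dien-2-ol (not isolated) | C=C(C)/C(CC/C(C)=C/CO[Si](c1ccccc1)(c1ccccc1)C(C)(C)C)=C(\C)C[C@@H](O[Si](C)(C)C(C)(C)C)CC(C)(C)C(O)C[N+](=O)[O-] | intermediate
23 | (1E,7E)-5-(TBSO)-8-[(E)-5-(TBDPSO)-3-methylpent-3-enyl]-3,3,7,9-tetramethyl-1-nitrodeca-1,7,9-triene | C=C(C)/C(CC/C(C)=C/CO[Si](c1ccccc1)(c1ccccc1)C(C)(C)C)=C(\C)C[C@@H](O[Si](C)(C)C(C)(C)C)CC(C)(C)/C=C/[N+](=O)[O-] | intermediate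
24 | 2α-(TBSO)-15-(TBDPSO)-6α-nitrolabda-8,13E-diene (5α-H, 10β-CH3) | CC(C)(C)[Si](C)(C)O[C@H]1CC(C)(C)[C@@H]2[C@@H]([N+](=O)[O-])CC(C)=C(CC/C(C)=C/CO[Si](c3ccccc3)(c3ccccc3)C(C)(C)C)[C@@]2(C)C1 | intermediate
25 | sodium nitronate of 24 (not isolated) | [Na+].CC(C)(C)[Si](C)(C)O[C@H]1CC(C)(C)[C@@H]2C(=[N+]([O-])[O-])CC(C)=C(CC/C(C)=C/CO[Si](c3ccccc3)(c3ccccc3)C(C)(C)C)[C@@]2(C)C1 | intermediate
26 | 2α-(TBSO)-15-(TBDPSO)labda-8,13E-dien-6-one | CC(C)(C)[Si](C)(C)O[C@H]1CC(C)(C)[C@@H]2C(=O)CC(C)=C(CC/C(C)=C/CO[Si](c3ccccc3)(c3ccccc3)C(C)(C)C)[C@@]2(C)C1 | intermediate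
27 | potassium 6,8-dienolate of 26 (not isolated) | [K+].CC(C)(C)[Si](C)(C)O[C@H]1CC(C)(C)[C@@H]2C([O-])=CC(C)=C(CC/C(C)=C/CO[Si](c3ccccc3)(c3ccccc3)C(C)(C)C)[C@@]2(C)C1 | intermediate
28 | 7α-hydroxy-2α-(TBSO)-15-(TBDPSO)labda-8,13E-dien-6-one | CC(C)(C)[Si](C)(C)O[C@H]1CC(C)(C)[C@@H]2C(=O)[C@@H](O)C(C)=C(CC/C(C)=C/CO[Si](c3ccccc3)(c3ccccc3)C(C)(C)C)[C@@]2(C)C1 | intermediate
29 | 2α,7α-dihydroxy-15-(TBDPSO)labda-8,13E-dien-6-one | O[C@H]1CC(C)(C)[C@@H]2C(=O)[C@@H](O)C(C)=C(CC/C(C)=C/CO[Si](c3ccccc3)(c3ccccc3)C(C)(C)C)[C@@]2(C)C1 | intermediate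
30 | 2α,7α-diacetoxy-15-(TBDPSO)labda-8,13E-dien-6-one | CC(=O)O[C@H]1CC(C)(C)[C@@H]2C(=O)[C@@H](OC(C)=O)C(C)=C(CC/C(C)=C/CO[Si](c3ccccc3)(c3ccccc3)C(C)(C)C)[C@@]2(C)C1 | intermediate
31 | 2α,7α-diacetoxy-15-(TBDPSO)labda-8,13E-dien-6β-ol | CC(=O)O[C@H]1CC(C)(C)[C@@H]2[C@H](O)[C@@H](OC(C)=O)C(C)=C(CC/C(C)=C/CO[Si](c3ccccc3)(c3ccccc3)C(C)(C)C)[C@@]2(C)C1 | intermediate
32 | 2α,7α-diacetoxy-6β-(3-methylbutanoyloxy)-15-(TBDPSO)labda-8,13E-diene | CC(=O)O[C@H]1CC(C)(C)[C@@H]2[C@H](OC(=O)CC(C)C)[C@@H](OC(C)=O)C(C)=C(CC/C(C)=C/CO[Si](c3ccccc3)(c3ccccc3)C(C)(C)C)[C@@]2(C)C1 | intermediate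
33 | 2α,7α-diacetoxy-6β-(3-methylbutanoyloxy)labda-8,13E-dien-15-ol (CNP0257091.1) | CC(=O)O[C@H]1CC(C)(C)[C@@H]2[C@H](OC(=O)CC(C)C)[C@@H](OC(C)=O)C(C)=C(CC/C(C)=C/CO)[C@@]2(C)C1 | target

**Step count and risks**

Total step count: 23. Longest linear sequence: 19 steps (steps 5–23 from 7; the branch through steps 1–4 and 9–23 is equally long).

Steps most likely to fail:

1. Step 16. The cycloaddition at the doubly congested C5–C10 bond may be slower than a [1,5]-hydrogen shift from the Z-methyl group of the diene or than polymerisation of the nitroalkene, and endo/exo discrimination (trans against cis ring fusion) may be poor. The fallback sets out from aldehyde 21 and uses a Lewis-acid-activated enal as dienophile at low temperature. Wittig olefination of 21 with (triphenylphosphoranylidene)acetaldehyde (toluene, 80 °C) should give the (E)-enal F1. Treatment with Et2AlCl (CH2Cl2, −78 → −20 °C) should then give, through the endo mode, the trans-fused 6α-formyl octalin F2. Condensation of F2 with morpholine (TsOH cat., toluene, water removal) gives the morpholine enamine F3. Oxidative cleavage of its C=C bond with CuCl and O2 in MeCN removes the extra carbon and returns the route at ketone 26.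

2. Step 18. Oxygen transfer may lose facial selectivity, or the new α-ketol may tautomerise through the enediol to the conjugated 6-hydroxy-8-en-7-one under the basic conditions. The fallback sets out from ketone 26 and installs the C7 acetate directly through the enol under acidic conditions, so no ketol alkoxide is formed. Pb(OAc)4 with BF3·OEt2 in benzene at rt should give the 7α-acetoxy ketone F4, by delivery to the less hindered α face. Methanolysis of the TBS ether (CSA, MeOH/CH2Cl2) gives the 2α-hydroxy-7α-acetoxy ketone F5, and acetylation (Ac2O, pyridine, DMAP) returns the route at diacetate 30.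

3. Step 13. The tertiary allylic sulfamate may ionise to a delocalised allyl cation, followed by proton loss from C1, C11 or the C10 methyl (isomeric dienes) or by scrambling of the C9=C10 geometry. The fallback sets out from enoate 18 and builds the terminal methylene by carbonyl olefination instead of elimination. Me(MeO)NH·HCl with i-PrMgCl (THF, −20 °C) converts 18 into the Weinreb amide F6. MeMgBr (THF, 0 °C) then gives the methyl ketone F7, and methylenation with methylenetriphenylphosphorane (from Ph3PCH3Br and KN(SiMe3)2, toluene, rt → 60 °C) returns the route at diene 20.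

**Further compounds**

F1 | step 16 | (2E,8E)-6-(TBSO)-9-[(E)-5-(TBDPSO)-3-methylpent-3-enyl]-4,4,8,10-tetramethylundeca-2,8,10-trienal | C=C(C)/C(CC/C(C)=C/CO[Si](c1ccccc1)(c1ccccc1)C(C)(C)C)=C(\C)C[C@@H](O[Si](C)(C)C(C)(C)C)CC(C)(C)/C=C/C=O
F2 | step 16 | 6α-formyl-2α-(TBSO)-15-(TBDPSO)labda-8,13E-diene | CC(C)(C)[Si](C)(C)O[C@H]1CC(C)(C)[C@@H]2[C@@H](C=O)CC(C)=C(CC/C(C)=C/CO[Si](c3ccccc3)(c3ccccc3)C(C)(C)C)[C@@]2(C)C1
F3 | step 16 | morpholine enamine of F2 (6-(morpholinomethylidene) octalin) | CC(C)(C)[Si](C)(C)O[C@H]1CC(C)(C)[C@@H]2C(=CN3CCOCC3)CC(C)=C(CC/C(C)=C/CO[Si](c4ccccc4)(c4ccccc4)C(C)(C)C)[C@@]2(C)C1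
F4 | step 18 | 7α-acetoxy-2α-(TBSO)-15-(TBDPSO)labda-8,13E-dien-6-one | CC(C)(C)[Si](C)(C)O[C@H]1CC(C)(C)[C@@H]2C(=O)[C@@H](OC(C)=O)C(C)=C(CC/C(C)=C/CO[Si](c3ccccc3)(c3ccccc3)C(C)(C)C)[C@@]2(C)C1
F5 | step 18 | 7α-acetoxy-2α-hydroxy-15-(TBDPSO)labda-8,13E-dien-6-one | O[C@H]1CC(C)(C)[C@@H]2C(=O)[C@@H](OC(C)=O)C(C)=C(CC/C(C)=C/CO[Si](c3ccccc3)(c3ccccc3)C(C)(C)C)[C@@]2(C)C1
F6 | step 13 | N-methoxy-N-methyl amide corresponding to ester 18 | CON(C)C(=O)/C(CC/C(C)=C/CO[Si](c1ccccc1)(c1ccccc1)C(C)(C)C)=C(\C)C[C@@H](O[Si](C)(C)C(C)(C)C)CC(C)(C)C(OC)OC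
F7 | step 13 | methyl ketone corresponding to ester 18 ((3E)-enone) | CC(=O)/C(CC/C(C)=C/CO[Si](c1ccccc1)(c1ccccc1)C(C)(C)C)=C(\C)C[C@@H](O[Si](C)(C)C(C)(C)C)CC(C)(C)C(OC)OC
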